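**Retrosynthetic overview**

1. Feature: the chain between ring A and ring B holds four methyl-branched trisubstituted E alkenes, C9=C10, C13=C14, C13'=C14' and C9'=C10'. Each is read as a terminal alkyne that takes up CH3 and a metal on the same side, and the metal then forms the next chain bond.
2. Disconnections: C14–C15 and C14'–C15' (the central C15=C15' comes from (E)-1-bromo-2-iodoethene, iodide used first, bromide second). C10–C11 and C10'–C11' (C11–C14 comes from (E)-1-bromo-4-(trimethylsilyl)but-1-en-3-yne). The four chain methyl groups come from Me3Al.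
3. Both ring dienynes (terminal C9≡C10) come from ring enol triflates by Heck vinylation with methyl vinyl ketone and enol phosphate elimination.
4. C2 (R, ring A) and C2' (S, ring B) come from one achiral exocyclic enal by conjugate reduction with the two antipodes of one imidazolidinone catalyst. The CH2CHO arm then becomes prenyl (Wittig) or CH=C(CH2OH)2 (Knoevenagel, hydride reduction).
5. Ring order: no ring is formed. Rings A and B are both the carbocycle of 2,2-dimethylcyclohexane-1,3-dione; the ring A half is completed first, the ring B half second, and the halves are joined last.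

Key step: step 11

Remark: carotenoid numbering is used (ring C1–C6, chain C7–C15, primes for the ring B half). The SMILES reads as 2R in ring A and 2'S in ring B, so the two rings belong to mirror-image series.

Assumption: the facial sense in steps 5 and 14 is assigned from the usual shielding model of the tert-butyl imidazolidinone iminium ion. Should the opposite sense hold, the two catalyst antipodes are exchanged between steps 5 and 14 and nothing else changes.

All polyene steps (11–13, 23–26) are run under argon in dim light.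

**Linchpins**

Step 1
Reactants: 1 acetylene; 2 iodine monobromide
Product: 3 (E)-1-bromo-2-iodoethene
Conditions: IBr, 48% aq HBr, acetylene stream, 0 °C
Reagents that add atoms: iodine monobromide 2, IBr
Why: Electrophilic halogen addition to an alkyne: the bridged iodonium ion is opened by bromide from the opposite side, so anti addition should give the E dihalide only.

Step 2
Reactants: 4 trimethylsilylacetylene; 3 (E)-1-bromo-2-iodoethene
Product: 7 (E)-1-bromo-4-(trimethylsilyl)but-1-en-3-yne, via lithium (trimethylsilyl)acetylide 5 (not isolated), via bromo[(trimethylsilyl)ethynyl]zinc 6 (not isolated)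
Conditions: n-BuLi, THF, −78 °C; ZnBr2, THF, 0 °C; 3 (1.1 equiv), Pd(PPh3)4 (2 mol %), 0 → 23 °C
Reagents that add atoms: n-BuLi, [Li]CCCC (lithium, only in 5); ZnBr2, Br[Zn]Br (zinc and bromine, only in 6)
Why: Negishi alkynyl–alkenyl coupling: zerovalent palladium inserts far faster into C–I than into C–Br, so the alkynylzinc should replace iodide alone, with retention of E geometry and with the bromide kept for steps 11 and 23.

**Common enal**

Step 3
Reactants: 8 2,2-dimethylcyclohexane-1,3-dione; 9 vinylmagnesium bromide
Product: 10 rac-3-ethenyl-3-hydroxy-2,2-dimethylcyclohexan-1-one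
Conditions: 9 (1.05 equiv), THF, −78 °C; cold aq NH4Cl
Reagents that add atoms: vinylmagnesium bromide 9, C=C[Mg]Br
Why: Grignard 1,2-addition to one of two equivalent carbonyl groups: the first-formed magnesium alkoxide shields the remaining neopentyl ketone, the cold quench forestalls retro-aldol opening, and the racemic carbinol centre is erased in step 4.

Step 4
Reactants: 10 rac-3-ethenyl-3-hydroxy-2,2-dimethylcyclohexan-1-one
Product: 11 (2E)-2-(2,2-dimethyl-3-oxocyclohexylidene)acetaldehyde (E expected as main isomer; the E/Z mixture is used)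
Conditions: [C5H5NH][CrO3Cl] (2.5 equiv), 4 Å sieves, CH2Cl2, 23 °C
Reagents that add atoms: pyridinium chlorochromate, [O-][Cr](=O)(=O)Cl.c1cc[nH+]cc1 (aldehyde oxygen)
Why: Babler–Dauben oxidative transposition: the tertiary allylic chromate ester shifts [3,3] to the primary allylic chromate, which collapses to the enal, the formyl group preferring the side away from the gem-dimethyl carbon and the E/Z composition being irrelevant for steps 5 and 14.

**Ring A half**

Step 5
Reactants: 11 (2E)-2-(2,2-dimethyl-3-oxocyclohexylidene)acetaldehyde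
Product: 12 2-[(1R)-2,2-dimethyl-3-oxocyclohexyl]acetaldehyde
Conditions: (S)-2-tert-butyl-3-methylimidazolidin-4-one·CF3CO2H (20 mol %), Hantzsch ester (1.2 equiv), CHCl3, −30 °C
Reagents that add atoms: none
Why: Iminium-catalysed asymmetric transfer hydrogenation (organocatalytic conjugate reduction) of a β,β-disubstituted enal: E and Z iminium ions interconvert through the dienamine, the E ion reacts faster and takes hydride at C2 on the face away from the catalyst tert-butyl group, the size gap between quaternary C1 and CH2-3 (akin to tert-butyl versus methyl) should secure 2R, and the hindered ketone forms no iminium ion.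

Step 6
Reactants: 12 2-[(1R)-2,2-dimethyl-3-oxocyclohexyl]acetaldehyde; 13 isopropyltriphenylphosphonium iodide
Product: 14 (3R)-2,2-dimethyl-3-(3-methylbut-2-enyl)cyclohexan-1-one
Conditions: 13, n-BuLi, THF, 0 °C; then 12, −78 → 0 °C
Reagents that add atoms: isopropyltriphenylphosphonium iodide 13, CC(C)[P+](c1ccccc1)(c1ccccc1)c1ccccc1.[I-]
Why: Wittig olefination: the non-stabilised ylide reacts with the aldehyde much faster than with the ketone next to a quaternary carbon, no alkene geometry arises, and C2 (β to the aldehyde) cannot epimerise.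

Step 7
Reactants: 14 (3R)-2,2-dimethyl-3-(3-methylbut-2-enyl)cyclohexan-1-one
Product: 15 (3R)-2,2,6-trimethyl-3-(3-methylbut-2-enyl)cyclohexan-1-one (both C6 epimers)
Conditions: LiN(i-Pr)2 (1.05 equiv), THF, −78 °C; MeI, −78 → 0 °C
Reagents that add atoms: methyl iodide, CI
Why: Enolate alkylation: the ketone has α-hydrogens on one side only (carotenoid C5), so a single enolate forms and MeI installs the C5 methyl group, the new centre being lost again in step 8.

Step 8
Reactants: 15 (3R)-2,2,6-trimethyl-3-(3-methylbut-2-enyl)cyclohexan-1-one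
Product: 16 ring A enol triflate, (5R)-2,6,6-trimethyl-5-(3-methylbut-2-enyl)cyclohex-1-en-1-yl trifluoromethanesulfonate
Conditions: LiN(i-Pr)2, THF, −78 → 0 °C; PhNTf2, 0 → 23 °C; H2O
Reagents that add atoms: N-phenylbis(trifluoromethanesulfonimide), O=S(=O)(N(c1ccccc1)S(=O)(=O)C(F)(F)F)C(F)(F)F
Why: Enol triflate formation: only the C5–H is left for deprotonation, so the tetrasubstituted C5=C6 enolate is the sole regioisomer and is trapped on oxygen.

Step 9
Reactants: 16 ring A enol triflate; 17 methyl vinyl ketone
Product: 18 ring A β-ionone analogue, (3E)-4-[(5R)-2,6,6-trimethyl-5-(3-methylbut-2-enyl)cyclohex-1-en-1-yl]but-3-en-2-one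
Conditions: 17 (4 equiv), Pd(OAc)2 (5 mol %), PPh3 (10 mol %), Et3N, DMF, 65 °C
Reagents that add atoms: methyl vinyl ketone 17, C=CC(C)=O
Why: Heck vinylation of an enol triflate with an enone: the alkenylpalladium species adds to the unsubstituted terminus of 17 and syn β-hydride elimination gives the E C7=C8 enone, while cyclisation onto the prenyl alkene would need a bridgehead alkene and is ruled out.

Step 10
Reactants: 18 ring A β-ionone analogue
Product: 20 ring A dienyne (C5=C6, E C7=C8, terminal C9≡C10, 2R), via ring A dienyl phosphate 19 (not isolated)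
Conditions: LiN(i-Pr)2 (1.05 equiv), THF, −78 °C; ClP(O)(OEt)2, −78 → 23 °C; LiN(i-Pr)2 (2.3 equiv), −78 → 23 °C; H2O
Reagents that add atoms: diethyl chlorophosphate, CCOP(=O)(Cl)OCC (phosphate group, only in 19)
Why: Methyl ketone to terminal alkyne by enol phosphate elimination: kinetic deprotonation at the acetyl methyl group, O-phosphorylation and base-induced loss of diethyl phosphate turn C9(=O)–CH3 into C9≡C10–H without touching C7=C8, as is established for β-ionone itself.

Step 11
Reactants: 20 ring A dienyne; 21 trimethylaluminium; 7 (E)-1-bromo-4-(trimethylsilyl)but-1-en-3-yne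
Product: 23 ring A all-E tetraenyne silylated at C14 (C5=C6, C7=C8, C9=C10, C11=C12, C13≡C14–SiMe3), via ring A C10 dimethylalane 22 (not isolated)
Conditions: 21 (2 equiv), Cp2ZrCl2 (0.25 equiv), (CH2Cl)2, 23 °C; volatiles off in vacuo; THF, 7 (1.05 equiv), ZnCl2 (0.3 equiv), Pd(PPh3)4 (5 mol %), 23 °C
Reagents that add atoms: trimethylaluminium 21, C[Al](C)C
Why: Me3Al and Cp2ZrCl2 (tetravalent zirconium) form a methylzirconocene–aluminium species that adds methyl and metal to the same side of the terminal C9≡C10 bond of 20, methyl to the internal C9 and metal to the terminal C10, which gives alane 22. ZnCl2 relays the alkenyl group from aluminium to the alkenylpalladium bromide formed by insertion of Pd(PPh3)4 (zerovalent palladium) into the C11–Br bond of 7, and reductive elimination forms C10–C11 with retention at both sp2 carbons. The closest known reaction type is zirconium-catalysed methylalumination of conjugated enynes followed by palladium- and zinc-cocatalysed Negishi coupling with alkenyl halides. No ring is closed and no stereocentre is created; C2 is remote from the reacting alkyne, has no acidic hydrogen and stays R. The step needs chemoselectivity for the alkyne, regioselectivity for methyl at C9 and integrity of the E alkenes: only the unhindered terminal alkyne undergoes carbometalation, whereas the trisubstituted prenyl alkene, the tetrasubstituted C5=C6 and the disubstituted C7=C8 are inert. The steric bias of a terminal alkyne places the metal on C10, and the alkyne of 7 is silyl-capped and meets no Me3Al because the excess is stripped first.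

Step 12
Reactants: 23 ring A C14-silylated tetraenyne
Product: 24 ring A terminal tetraenyne (C13≡C14–H)
Conditions: K2CO3 (0.2 equiv), MeOH/THF, 23 °C
Reagents that add atoms: none
Why: Protodesilylation of an alkynylsilane: methoxide attacks silicon and methanol protonates the released acetylide under conditions too mild to isomerise the tetraene.

Step 13
Reactants: 24 ring A terminal tetraenyne; 21 trimethylaluminium; 3 (E)-1-bromo-2-iodoethene
Product: 26 ring A all-E hexaenyl bromide (bromine on C15'), via ring A C14 dimethylalane 25 (not isolated)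
Conditions: 21 (2 equiv), Cp2ZrCl2 (0.25 equiv), (CH2Cl)2, 23 °C; volatiles off; THF solution added slowly to 3 (1.5 equiv), ZnCl2 (0.3 equiv), Pd(PPh3)4 (5 mol %), THF, 0 → 23 °C; used at once
Reagents that add atoms: trimethylaluminium 21, C[Al](C)C
Why: Second zirconium-catalysed methylalumination and Negishi coupling: syn addition puts CH3 on C13 and aluminium on C14, and since C–I of 3 undergoes oxidative addition ahead of C–Br, slow addition of the alane to excess 3 should stop at the E,E bromide.

**Ring B half**

Step 14
Reactants: 11 (2E)-2-(2,2-dimethyl-3-oxocyclohexylidene)acetaldehyde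
Product: 27 2-[(1S)-2,2-dimethyl-3-oxocyclohexyl]acetaldehyde
Conditions: (R)-2-tert-butyl-3-methylimidazolidin-4-one·CF3CO2H (20 mol %), Hantzsch ester (1.2 equiv), CHCl3, −30 °C
Reagents that add atoms: none
Why: The same iminium-catalysed asymmetric transfer hydrogenation as in step 5 with the mirror-image catalyst, so hydride reaches C2' from the opposite face and sets 2'S.

Step 15
Reactants: 27 2-[(1S)-2,2-dimethyl-3-oxocyclohexyl]acetaldehyde; 28 dimethyl malonate
Product: 29 dimethyl 2-{2-[(1S)-2,2-dimethyl-3-oxocyclohexyl]ethylidene}propanedioate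
Conditions: 28 (1.1 equiv), piperidine (10 mol %), AcOH (10 mol %), cyclohexane, reflux, Dean–Stark trap
Reagents that add atoms: dimethyl malonate 28, COC(=O)CC(=O)OC
Why: Knoevenagel condensation: piperidinium acetate condenses the unhindered β-branched aldehyde with the malonate under water removal, the hindered ketone stays out, and two identical ester groups make alkene geometry void.

Step 16
Reactants: 29 alkylidene malonate
Product: 30 2-{2-[(1S)-3-hydroxy-2,2-dimethylcyclohexyl]ethylidene}propane-1,3-diol (both ring carbinol epimers)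
Conditions: i-Bu2AlH (7 equiv), CH2Cl2, −78 → 0 °C; aq Rochelle salt
Reagents that add atoms: none
Why: 1,2-Reduction of an alkylidene malonate with an electrophilic aluminium hydride: i-Bu2AlH takes both esters to allylic alcohols in preference to conjugate reduction, and the unavoidable reduction of the ring ketone is accepted and reversed in step 18.

Step 17
Reactants: 30 triol
Product: 31 (3S)-3-{4-(tert-butyldimethylsilyloxy)-3-[(tert-butyldimethylsilyloxy)methyl]but-2-enyl}-2,2-dimethylcyclohexan-1-ol (both C1 epimers)
Conditions: TBSCl (2.2 equiv), imidazole (4 equiv), CH2Cl2/DMF, 0 °C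
Reagents that add atoms: tert-butyldimethylsilyl chloride, CC(C)(C)[Si](C)(C)Cl
Why: Selective silylation: the two primary allylic hydroxyl groups react far faster than the secondary hydroxyl next to the quaternary carbon.

Step 18
Reactants: 31 bis-silyl ether alcohol
Product: 32 (3S)-3-{4-(tert-butyldimethylsilyloxy)-3-[(tert-butyldimethylsilyloxy)methyl]but-2-enyl}-2,2-dimethylcyclohexan-1-one
Conditions: Dess–Martin periodinane (1.3 equiv), CH2Cl2, 23 °C
Reagents that add atoms: none
Why: Dess–Martin oxidation: the only free alcohol is oxidised under near-neutral conditions that leave the silyl ethers, the trisubstituted alkene and C2' untouched, and both carbinol epimers converge on one ketone.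

Step 19
Reactants: 32 ring B ketone
Product: 33 6-methyl derivative of 32, (3S)-configured (both C6 epimers)
Conditions: LiN(i-Pr)2 (1.05 equiv), THF, −78 °C; MeI, −78 → 0 °C
Reagents that add atoms: methyl iodide, CI
Why: Enolate alkylation as in step 7: one enolisable side only, and silyl ethers are inert to the amide base.

Step 20
Reactants: 33 ring B methyl ketone
Product: 34 ring B enol triflate (C5'=C6'–OTf, 2'S)
Conditions: LiN(i-Pr)2, THF, −78 → 0 °C; PhNTf2, 0 → 23 °C; H2O
Reagents that add atoms: N-phenylbis(trifluoromethanesulfonimide), O=S(=O)(N(c1ccccc1)S(=O)(=O)C(F)(F)F)C(F)(F)F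
Why: Enol triflate formation as in step 8, with the single remaining α-hydrogen fixing the regiochemistry.

Step 21
Reactants: 34 ring B enol triflate; 17 methyl vinyl ketone
Product: 35 ring B β-ionone analogue (E C7'=C8', 2'S, bis-silyl ether)
Conditions: 17 (4 equiv), Pd(OAc)2 (5 mol %), PPh3 (10 mol %), Et3N, DMF, 65 °C
Reagents that add atoms: methyl vinyl ketone 17, C=CC(C)=O
Why: Heck vinylation as in step 9; allylic silyl ethers are not ionised by zerovalent palladium and survive Et3N in DMF.

Step 22
Reactants: 35 ring B β-ionone analogue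
Product: 37 ring B dienyne (terminal C9'≡C10', 2'S, bis-silyl ether), via ring B dienyl phosphate 36 (not isolated)
Conditions: LiN(i-Pr)2 (1.05 equiv), THF, −78 °C; ClP(O)(OEt)2, −78 → 23 °C; LiN(i-Pr)2 (2.3 equiv), −78 → 23 °C; H2O
Reagents that add atoms: diethyl chlorophosphate, CCOP(=O)(Cl)OCC (phosphate group, only in 36)
Why: Enol phosphate elimination as in step 10, with the silyl ethers as spectators.

Step 23
Reactants: 37 ring B dienyne; 21 trimethylaluminium; 7 (E)-1-bromo-4-(trimethylsilyl)but-1-en-3-yne
Product: 39 ring B all-E tetraenyne silylated at C14', via ring B C10' dimethylalane 38 (not isolated)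
Conditions: 21 (3 equiv), Cp2ZrCl2 (0.25 equiv), (CH2Cl)2, 23 °C; volatiles off; THF, 7 (1.05 equiv), ZnCl2 (0.3 equiv), Pd(PPh3)4 (5 mol %), 23 °C
Reagents that add atoms: trimethylaluminium 21, C[Al](C)C
Why: Zirconium-catalysed methylalumination and Negishi coupling as in step 11, with extra Me3Al to cover coordination to the two silyl ether oxygens, which are otherwise tolerated.

Step 24
Reactants: 39 ring B C14'-silylated tetraenyne
Product: 40 ring B terminal tetraenyne (C13'≡C14'–H, bis-silyl ether)
Conditions: K2CO3 (0.2 equiv), MeOH/THF, 23 °C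
Reagents that add atoms: none
Why: Protodesilylation of the alkynylsilane: carbonate in methanol cleaves C(sp)–SiMe3 but not the bulky O–SiMe2t-Bu groups.

Step 25
Reactants: 40 ring B terminal tetraenyne; 21 trimethylaluminium; 26 ring A hexaenyl bromide
Product: 42 bis(tert-butyldimethylsilyl) ether of the target (all-E, 2R,2'S), via ring B C14' dimethylalane 41 (not isolated)
Conditions: 21 (3 equiv), Cp2ZrCl2 (0.25 equiv), (CH2Cl)2, 23 °C; volatiles off; THF, 26 (0.9 equiv), ZnCl2 (0.3 equiv), Pd(PPh3)4 (5 mol %), 23 °C
Reagents that add atoms: trimethylaluminium 21, C[Al](C)C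
Why: Methylalumination and Negishi alkenyl–alkenyl coupling: CH3 goes to C13' and aluminium to C14', and stereoretentive coupling with the C15'–Br bond of 26 closes the all-E chain at C14'–C15' without any equilibrating step.

Step 26
Reactants: 42 bis-silyl ether of the target
Product: 43 target, (2R,2'S)-2-(3-methylbut-2-enyl)-2'-[4-hydroxy-3-(hydroxymethyl)but-2-enyl]-β,β-carotene
Conditions: n-Bu4NF (3 equiv), THF, 0 → 23 °C; H2O
Reagents that add atoms: none
Why: Fluoride desilylation: the strong Si–F bond drives cleavage of both primary silyl ethers under non-acidic conditions that the polyene tolerates.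

**Compound list**

1 | acetylene | C#C | starting material
2 | iodine monobromide | IBr | starting material
3 | (E)-1-bromo-2-iodoethene | Br/C=C/I | intermediate
4 | trimethylsilylacetylene | C#C[Si](C)(C)C | starting material
5 | lithium (trimethylsilyl)acetylide | [Li]C#C[Si](C)(C)C | intermediate
6 | bromo[(trimethylsilyl)ethynyl]zinc | Br[Zn]C#C[Si](C)(C)C | intermediate
7 | (E)-1-bromo-4-(trimethylsilyl)but-1-en-3-yne | Br/C=C/C#C[Si](C)(C)C | intermediate
8 | 2,2-dimethylcyclohexane-1,3-dione | CC1(C)C(=O)CCCC1=O | starting material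
9 | vinylmagnesium bromide | C=C[Mg]Br | starting material
10 | rac-3-ethenyl-3-hydroxy-2,2-dimethylcyclohexan-1-one | C=CC1(O)CCCC(=O)C1(C)C | intermediate
11 | (2E)-2-(2,2-dimethyl-3-oxocyclohexylidene)acetaldehyde | O=C/C=C1\CCCC(=O)C1(C)C | intermediate
12 | 2-[(1R)-2,2-dimethyl-3-oxocyclohexyl]acetaldehyde | O=CC[C@H]1CCCC(=O)C1(C)C | intermediate
13 | isopropyltriphenylphosphonium iodide | CC(C)[P+](c1ccccc1)(c1ccccc1)c1ccccc1.[I-] | starting material
14 | (3R)-2,2-dimethyl-3-(3-methylbut-2-enyl)cyclohexan-1-one | CC(C)=CC[C@H]1CCCC(=O)C1(C)C | intermediate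
15 | (3R)-2,2,6-trimethyl-3-(3-methylbut-2-enyl)cyclohexan-1-one, C6 epimers | CC(C)=CC[C@H]1CCC(C)C(=O)C1(C)C | intermediate
16 | ring A enol triflate | CC(C)=CC[C@H]1CCC(C)=C(OS(=O)(=O)C(F)(F)F)C1(C)C | intermediate
17 | methyl vinyl ketone | C=CC(C)=O | starting material
18 | ring A β-ionone analogue | CC(C)=CC[C@H]1CCC(C)=C(/C=C/C(C)=O)C1(C)C | intermediate
19 | ring A dienyl diethyl phosphate | CC(C)=CC[C@H]1CCC(C)=C(/C=C/C(=C)OP(=O)(OCC)OCC)C1(C)C | intermediate
20 | ring A dienyne | CC(C)=CC[C@H]1CCC(C)=C(/C=C/C#C)C1(C)C | intermediate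
21 | trimethylaluminium | C[Al](C)C | starting material
22 | ring A C10 dimethylalane | CC(C)=CC[C@H]1CCC(C)=C(/C=C/C(C)=C/[Al](C)C)C1(C)C | intermediate
23 | ring A C14-silylated tetraenyne | CC(C)=CC[C@H]1CCC(C)=C(/C=C/C(C)=C/C=C/C#C[Si](C)(C)C)C1(C)C | intermediate
24 | ring A terminal tetraenyne | CC(C)=CC[C@H]1CCC(C)=C(/C=C/C(C)=C/C=C/C#C)C1(C)C | intermediate
25 | ring A C14 dimethylalane | CC(C)=CC[C@H]1CCC(C)=C(/C=C/C(C)=C/C=C/C(C)=C/[Al](C)C)C1(C)C | intermediate
26 | ring A hexaenyl bromide | CC(C)=CC[C@H]1CCC(C)=C(/C=C/C(C)=C/C=C/C(C)=C/C=C/Br)C1(C)C | intermediate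
27 | 2-[(1S)-2,2-dimethyl-3-oxocyclohexyl]acetaldehyde | O=CC[C@@H]1CCCC(=O)C1(C)C | intermediate
28 | dimethyl malonate | COC(=O)CC(=O)OC | starting material
29 | ring B alkylidene malonate | COC(=O)C(=CC[C@@H]1CCCC(=O)C1(C)C)C(=O)OC | intermediate
30 | ring B triol, carbinol epimers | OCC(CO)=CC[C@@H]1CCCC(O)C1(C)C | intermediate
31 | ring B bis-silyl ether alcohol | CC(C)(C)[Si](C)(C)OCC(CO[Si](C)(C)C(C)(C)C)=CC[C@@H]1CCCC(O)C1(C)C | intermediate
32 | ring B bis-silyl ether ketone | CC(C)(C)[Si](C)(C)OCC(CO[Si](C)(C)C(C)(C)C)=CC[C@@H]1CCCC(=O)C1(C)C | intermediate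
33 | ring B methyl ketone, C6 epimers | CC(C)(C)[Si](C)(C)OCC(CO[Si](C)(C)C(C)(C)C)=CC[C@@H]1CCC(C)C(=O)C1(C)C | intermediate
34 | ring B enol triflate | CC(C)(C)[Si](C)(C)OCC(CO[Si](C)(C)C(C)(C)C)=CC[C@@H]1CCC(C)=C(OS(=O)(=O)C(F)(F)F)C1(C)C | intermediate
35 | ring B β-ionone analogue | CC(C)(C)[Si](C)(C)OCC(CO[Si](C)(C)C(C)(C)C)=CC[C@@H]1CCC(C)=C(/C=C/C(C)=O)C1(C)C | intermediate
36 | ring B dienyl diethyl phosphate | CC(C)(C)[Si](C)(C)OCC(CO[Si](C)(C)C(C)(C)C)=CC[C@@H]1CCC(C)=C(/C=C/C(=C)OP(=O)(OCC)OCC)C1(C)C | intermediate
37 | ring B dienyne | CC(C)(C)[Si](C)(C)OCC(CO[Si](C)(C)C(C)(C)C)=CC[C@@H]1CCC(C)=C(/C=C/C#C)C1(C)C | intermediate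
38 | ring B C10' dimethylalane | CC(C)(C)[Si](C)(C)OCC(CO[Si](C)(C)C(C)(C)C)=CC[C@@H]1CCC(C)=C(/C=C/C(C)=C/[Al](C)C)C1(C)C | intermediate
39 | ring B C14'-silylated tetraenyne | CC(C)(C)[Si](C)(C)OCC(CO[Si](C)(C)C(C)(C)C)=CC[C@@H]1CCC(C)=C(/C=C/C(C)=C/C=C/C#C[Si](C)(C)C)C1(C)C | intermediate
40 | ring B terminal tetraenyne | CC(C)(C)[Si](C)(C)OCC(CO[Si](C)(C)C(C)(C)C)=CC[C@@H]1CCC(C)=C(/C=C/C(C)=C/C=C/C#C)C1(C)C | intermediate
41 | ring B C14' dimethylalane | CC(C)(C)[Si](C)(C)OCC(CO[Si](C)(C)C(C)(C)C)=CC[C@@H]1CCC(C)=C(/C=C/C(C)=C/C=C/C(C)=C/[Al](C)C)C1(C)C | intermediate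
42 | bis(tert-butyldimethylsilyl) ether of the target | CC(C)=CC[C@H]1CCC(C)=C(/C=C/C(C)=C/C=C/C(C)=C/C=C/C=C(C)/C=C/C=C(C)/C=C/C2=C(C)CC[C@@H](CC=C(CO[Si](C)(C)C(C)(C)C)CO[Si](C)(C)C(C)(C)C)C2(C)C)C1(C)C | intermediate
43 | CNP0213288.1 | CC(C)=CC[C@H]1CCC(C)=C(/C=C/C(C)=C/C=C/C(C)=C/C=C/C=C(C)/C=C/C=C(C)/C=C/C2=C(C)CC[C@@H](CC=C(CO)CO)C2(C)C)C1(C)C | target

**Step count**

Total step count: 26.
Longest linear sequence: 15 steps (3, 4, 14–26).

**Steps most likely to fail**

Step 5 (its mirror image, step 14, shares the risk). Iminium formation at the congested exocyclic enal may be slow, or facial selectivity in the hydride transfer may be poor.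
- The fallback replaces organocatalysis by hydroxyl-directed metal-catalysed hydrogenation. It sets out from 11 and comes back at 12.
- The aldehyde alone is reduced (NaBH4, EtOH/CH2Cl2, −78 °C) to (E)-3-(2-hydroxyethylidene)-2,2-dimethylcyclohexan-1-one F1, which is freed from its Z isomer by chromatography.
- Asymmetric hydrogenation of this allylic alcohol with Ru(OAc)2[(R)-BINAP] and H2 in MeOH should give (3R)-3-(2-hydroxyethyl)-2,2-dimethylcyclohexan-1-one F2. The ligand antipode is chosen by analogy with E-configured 3,3-disubstituted allylic alcohols.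
- Dess–Martin oxidation of F2 leads back to 12.
- With Ru(OAc)2[(S)-BINAP] the same sequence should give (3S)-3-(2-hydroxyethyl)-2,2-dimethylcyclohexan-1-one F3, whose oxidation comes back at 27.

Step 9. Oxidative addition at the tetrasubstituted triflate, flanked by a quaternary carbon and a methyl-bearing carbon, may be sluggish, so that triflate cleavage or polymerisation of the enone takes over.
- The fallback avoids the triflate and the ionone stage altogether. It sets out from 15 and 7 and comes back at 20.
- Bromine–lithium exchange on 7 (t-BuLi, 2 equiv, Et2O, −78 °C) gives (E)-4-(trimethylsilyl)but-1-en-3-ynyllithium F4.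
- F4 adds to ketone 15 to give the tertiary allylic alcohol F5.
- Dehydration with the Burgess reagent (toluene, 50 °C) can only take the C5 hydrogen and should give the C10-silylated ring A dienyne F6.
- K2CO3 in MeOH converts F6 into 20.

Step 11. Regiocontrol of the methylalumination on the conjugated dienyne may be incomplete. The alane may be protonated before coupling, or homocoupling and erosion of E geometry may occur during the cross-coupling.
- The fallback builds C9=C10 and C11=C12 by carbonyl olefination. It sets out from 18 and comes back at 23.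
- Horner–Wadsworth–Emmons reaction of 18 with diethyl cyanomethylphosphonate (NaH, THF) gives the (9E)-trienenitrile F7 after separation from its 9Z isomer.
- i-Bu2AlH (toluene, −78 °C) followed by mild acid hydrolysis gives the (9E)-trienal F8.
- A second Horner–Wadsworth–Emmons reaction with diethyl [3-(trimethylsilyl)prop-2-yn-1-yl]phosphonate (LiN(SiMe3)2, THF, −78 → 0 °C) forms the E C11=C12 bond and delivers 23.

**Further compounds**

F1 | step 5 | (E)-3-(2-hydroxyethylidene)-2,2-dimethylcyclohexan-1-one | OC/C=C1\CCCC(=O)C1(C)C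
F2 | step 5 | (3R)-3-(2-hydroxyethyl)-2,2-dimethylcyclohexan-1-one | OCC[C@H]1CCCC(=O)C1(C)C
F3 | step 5 | (3S)-3-(2-hydroxyethyl)-2,2-dimethylcyclohexan-1-one | OCC[C@@H]1CCCC(=O)C1(C)C
F4 | step 9 | (E)-4-(trimethylsilyl)but-1-en-3-ynyllithium | [Li]/C=C/C#C[Si](C)(C)C
F5 | step 9 | (3R)-2,2,6-trimethyl-3-(3-methylbut-2-enyl)-1-[(E)-4-(trimethylsilyl)but-1-en-3-ynyl]cyclohexan-1-ol, diastereomers | CC(C)=CC[C@H]1CCC(C)C(O)(/C=C/C#C[Si](C)(C)C)C1(C)C
F6 | step 9 | C10-silylated ring A dienyne | CC(C)=CC[C@H]1CCC(C)=C(/C=C/C#C[Si](C)(C)C)C1(C)C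
F7 | step 11 | ring A (7E,9E)-trienenitrile | CC(C)=CC[C@H]1CCC(C)=C(/C=C/C(C)=C/C#N)C1(C)C
F8 | step 11 | ring A (7E,9E)-trienal | CC(C)=CC[C@H]1CCC(C)=C(/C=C/C(C)=C/C=O)C1(C)C
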